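**Retrosynthetic overview**

- Target 21 comes from its 2,2,2-trichloroethyl ester 20. The acid is unmasked last with Zn/AcOH, which should leave the allylic acetate, the free phenols and the Z alkene alone.
- The strategy rests on the benzene ring: C1 carries CO2H, C2 and C4 carry OH, C6 carries the C15 chain. C2–C5 is an acetoacetate unit (oxygen on C2 and C4) and C1–C6 is an alk-2-ynoate. Cutting C1–C2 and C5–C6 gives bis-silyloxy diene 17 and chain-bearing ynoate 13. This one ring is the only ring and is formed in the penultimate step.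
- Ynoate 13 comes from terminal alkyne 8 (acylation with the chloroformate, then silyl-to-acetyl exchange). Alkyne 8 comes from silylated (R)-oct-1-yn-3-ol by alkylation with 1-bromo-7-chloroheptane, Z-selective semihydrogenation and acetylide displacement of chloride. The C10' stereocenter is bought.
- Diene 17 comes from methyl acetoacetate by two silylations.

Key step: step 10

Assumption: the enol-ether geometries written for 15, 16 and 17 are nominal. Either isomer or a mixture should serve, because these double bonds are consumed on the way to the arene.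

**Route**

Step 1
Reactants: 1 (R)-oct-1-yn-3-ol
Product: 2 (R)-tert-butyldimethyl(oct-1-yn-3-yloxy)silane
Conditions: TBSCl, imidazole, DMF, rt
Reagents that add atoms: tert-butyldimethylsilyl chloride, CC(C)(C)[Si](C)(C)Cl
Why: Imidazole-mediated O-silylation of a secondary propargylic alcohol; the C–O bond is not broken, so the R centre is retained.

Step 2
Reactants: 2 (R)-tert-butyldimethyl(oct-1-yn-3-yloxy)silane; 3 1-bromo-7-chloroheptane
Product: 5 (10R)-10-(tert-butyldimethylsilyloxy)-1-chloropentadec-8-yne, via lithium acetylide 4 (not isolated)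
Conditions: n-BuLi, THF, −78 °C; then 3 (excess), DMPU, −78 °C → rt
Reagents that add atoms: none
Why: SN2 alkylation of a lithium acetylide, in which bromide is displaced much faster than chloride, should leave the chloride as the handle for the next chain extension.

Step 3
Reactants: 5 (10R)-10-(tert-butyldimethylsilyloxy)-1-chloropentadec-8-yne
Product: 6 (8Z,10R)-10-(tert-butyldimethylsilyloxy)-1-chloropentadec-8-ene
Conditions: H2 (1 atm), Pd/CaCO3 poisoned with Pb(OAc)2, quinoline, hexane, rt
Reagents that add atoms: none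
Why: Lindlar-type semihydrogenation delivers both hydrogens syn on the poisoned palladium surface and should stop at the Z alkene; the alkyl chloride and the silyl ether are inert.

Step 4
Reactants: 6 (8Z,10R)-10-(tert-butyldimethylsilyloxy)-1-chloropentadec-8-ene; 7 lithium acetylide–ethane-1,2-diamine complex
Product: 8 (10Z,12R)-12-(tert-butyldimethylsilyloxy)heptadec-10-en-1-yne
Conditions: LiC≡CH·H2NCH2CH2NH2 (excess), NaI (cat.), DMSO, rt
Reagents that add atoms: none
Why: SN2 displacement of the primary chloride by acetylide in DMSO, assisted by in-situ Finkelstein exchange to the iodide, should give the terminal alkyne.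

Step 5
Reactants: 8 (10Z,12R)-12-(tert-butyldimethylsilyloxy)heptadec-10-en-1-yne; 9 2,2,2-trichloroethyl chloroformate
Product: 11 2,2,2-trichloroethyl (11Z,13R)-13-(tert-butyldimethylsilyloxy)octadec-11-en-2-ynoate, via lithium acetylide 10 (not isolated)
Conditions: n-BuLi, THF, −78 °C; then transfer into 9 (excess), THF, −78 → −20 °C
Reagents that add atoms: none
Why: C-acylation of a lithium acetylide with a chloroformate gives the alk-2-ynoate; inverse addition into excess chloroformate at low temperature should suppress a second addition.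

Step 6
Reactants: 11 2,2,2-trichloroethyl (11Z,13R)-13-(tert-butyldimethylsilyloxy)octadec-11-en-2-ynoate
Product: 12 2,2,2-trichloroethyl (11Z,13R)-13-hydroxyoctadec-11-en-2-ynoate
Conditions: HF·pyridine, THF/pyridine, 0 °C → rt
Reagents that add atoms: none
Why: Fluoride-driven desilylation under buffered, weakly acidic conditions avoids a naked alkoxide or fluoride that could add to the ynoate, and does not touch the C13–O bond.

Step 7
Reactants: 12 2,2,2-trichloroethyl (11Z,13R)-13-hydroxyoctadec-11-en-2-ynoate
Product: 13 2,2,2-trichloroethyl (11Z,13R)-13-acetoxyoctadec-11-en-2-ynoate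
Conditions: Ac2O, pyridine, DMAP (cat.), CH2Cl2, 0 °C
Reagents that add atoms: acetic anhydride, CC(=O)OC(C)=O
Why: DMAP-catalysed O-acetylation of the secondary allylic alcohol proceeds with retention at C13 (acyl transfer to oxygen only); the acetate goes on now because selective acetylation in the presence of free phenols would not be possible later.

Step 8
Reactants: 14 methyl acetoacetate
Product: 15 methyl (2E)-3-(trimethylsilyloxy)but-2-enoate
Conditions: Me3SiCl, Et3N, hexane, rt
Reagents that add atoms: chlorotrimethylsilane, C[Si](C)(C)Cl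
Why: O-silylation of the β-keto ester enol (silyl enol ether formation) under amine base is standard for acetoacetates.

Step 9
Reactants: 15 methyl (2E)-3-(trimethylsilyloxy)but-2-enoate
Product: 17 (1E)-1-methoxy-1,3-bis(trimethylsilyloxy)buta-1,3-diene, via lithium dienolate 16 (not isolated)
Conditions: LiN(iPr)2, THF, −78 °C; then Me3SiCl, −78 → 0 °C; non-aqueous work-up, used freshly distilled
Reagents that add atoms: chlorotrimethylsilane, C[Si](C)(C)Cl
Why: γ-Deprotonation of the silyloxy crotonate gives the vinylogous ester enolate, and O-silylation of it furnishes the bis-silyl dienol ether (ketene silyl acetal formation).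

Step 10
Reactants: 13 2,2,2-trichloroethyl (11Z,13R)-13-acetoxyoctadec-11-en-2-ynoate; 17 (1E)-1-methoxy-1,3-bis(trimethylsilyloxy)buta-1,3-diene
Product: 20 2,2,2-trichloroethyl 6-[(8Z,10R)-10-acetoxypentadec-8-en-1-yl]-2,4-dihydroxybenzoate, via cyclohexadiene cycloadduct 18 (not isolated), via aryl silyl ether 19 (not isolated)
Conditions: 17 (2–3 equiv), toluene, 110 °C, sealed tube; then 1 M HCl (aq)/THF, rt, brief
Reagents that add atoms: none
Why: Diene 17, the bis-silyl dienolate of acetoacetate, adds thermally across the electron-poor triple bond of 13 in a normal-demand Diels–Alder reaction, forming ring bonds C5–C6 and C1–C2 and giving cyclohexa-1,4-diene 18. The ring is closed by this intermolecular [4+2] event (in the stepwise limit, Michael addition of the CH2 terminus to the ynoate β-carbon followed by 6-exo-trig closure of the allenolate α-carbon onto the silylated ester carbon), and the connectivity is the same either way. Adduct 18 aromatises by expelling MeOSiMe3 from its ketal carbon and enolising to phenol 19, whose remaining aryl silyl ether is hydrolysed in the mildly acidic work-up to give 20. The closest known reaction type is the Diels–Alder/aromatisation of 1,1-dioxygenated 3-silyloxybuta-1,3-dienes with alk-2-ynoates to 6-substituted resorcylates. No lasting stereocenter is created (the ketal carbon of 18 disappears on aromatisation), and the R centre at C10' and the Z alkene are remote spectators. The selectivity required is regiochemical and is secured by polarity matching: the unsubstituted, most nucleophilic diene terminus bonds to the electrophilic, chain-bearing β-carbon, so the chain ends up at C6 and the ketal-derived OH at C2, while the isolated Z alkene and the acetate are not dienophilic.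

Step 11
Reactants: 20 2,2,2-trichloroethyl 6-[(8Z,10R)-10-acetoxypentadec-8-en-1-yl]-2,4-dihydroxybenzoate
Product: 21 6-[(8Z,10R)-10-acetoxypentadec-8-en-1-yl]-2,4-dihydroxybenzoic acid
Conditions: Zn dust, AcOH/THF, rt
Reagents that add atoms: none
Why: Zinc-mediated reductive β-elimination of the trichloroethyl ester (C–Cl insertion, loss of 1,1-dichloroethene) frees the acid without hydrolytic conditions, so the acetate, the phenols, the Z alkene and the decarboxylation-prone resorcylic acid should survive.

**Compound list**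

1 | (R)-oct-1-yn-3-ol | CCCCC[C@H](C#C)O | starting material
2 | (R)-tert-butyldimethyl(oct-1-yn-3-yloxy)silane | CCCCC[C@H](C#C)O[Si](C)(C)C(C)(C)C | intermediate
3 | 1-bromo-7-chloroheptane | ClCCCCCCCBr | starting material
4 | [(3R)-3-(tert-butyldimethylsilyloxy)oct-1-yn-1-yl]lithium | CCCCC[C@H](C#C[Li])O[Si](C)(C)C(C)(C)C | intermediate
5 | (10R)-10-(tert-butyldimethylsilyloxy)-1-chloropentadec-8-yne | CCCCC[C@H](C#CCCCCCCCCl)O[Si](C)(C)C(C)(C)C | intermediate
6 | (8Z,10R)-10-(tert-butyldimethylsilyloxy)-1-chloropentadec-8-ene | CCCCC[C@H](/C=C\CCCCCCCCl)O[Si](C)(C)C(C)(C)C | intermediate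
7 | lithium acetylide–ethane-1,2-diamine complex | [Li+].[C-]#C.NCCN | starting material
8 | (10Z,12R)-12-(tert-butyldimethylsilyloxy)heptadec-10-en-1-yne | CCCCC[C@H](/C=C\CCCCCCCC#C)O[Si](C)(C)C(C)(C)C | intermediate
9 | 2,2,2-trichloroethyl chloroformate | ClC(=O)OCC(Cl)(Cl)Cl | starting material
10 | [(10Z,12R)-12-(tert-butyldimethylsilyloxy)heptadec-10-en-1-yn-1-yl]lithium | CCCCC[C@H](/C=C\CCCCCCCC#C[Li])O[Si](C)(C)C(C)(C)C | intermediate
11 | 2,2,2-trichloroethyl (11Z,13R)-13-(tert-butyldimethylsilyloxy)octadec-11-en-2-ynoate | CCCCC[C@H](/C=C\CCCCCCCC#CC(=O)OCC(Cl)(Cl)Cl)O[Si](C)(C)C(C)(C)C | intermediate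
12 | 2,2,2-trichloroethyl (11Z,13R)-13-hydroxyoctadec-11-en-2-ynoate | CCCCC[C@H](/C=C\CCCCCCCC#CC(=O)OCC(Cl)(Cl)Cl)O | intermediate
13 | 2,2,2-trichloroethyl (11Z,13R)-13-acetoxyoctadec-11-en-2-ynoate | CCCCC[C@H](/C=C\CCCCCCCC#CC(=O)OCC(Cl)(Cl)Cl)OC(C)=O | intermediate
14 | methyl acetoacetate | CC(=O)CC(=O)OC | starting material
15 | methyl (2E)-3-(trimethylsilyloxy)but-2-enoate | COC(=O)/C=C(\C)O[Si](C)(C)C | intermediate
16 | lithium (1Z)-1-methoxy-3-(trimethylsilyloxy)buta-1,3-dien-1-olate | CO/C(O[Li])=C\C(=C)O[Si](C)(C)C | intermediate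
17 | (1E)-1-methoxy-1,3-bis(trimethylsilyloxy)buta-1,3-diene | CO/C(O[Si](C)(C)C)=C\C(=C)O[Si](C)(C)C | intermediate
18 | 2,2,2-trichloroethyl 2-[(8Z,10R)-10-acetoxypentadec-8-en-1-yl]-6-methoxy-4,6-bis(trimethylsilyloxy)cyclohexa-1,4-diene-1-carboxylate (C6 configuration undefined) | CCCCC[C@H](/C=C\CCCCCCCC1=C(C(=O)OCC(Cl)(Cl)Cl)C(OC)(O[Si](C)(C)C)C=C(O[Si](C)(C)C)C1)OC(C)=O | intermediate
19 | 2,2,2-trichloroethyl 6-[(8Z,10R)-10-acetoxypentadec-8-en-1-yl]-2-hydroxy-4-(trimethylsilyloxy)benzoate | CCCCC[C@H](/C=C\CCCCCCCc1cc(O[Si](C)(C)C)cc(O)c1C(=O)OCC(Cl)(Cl)Cl)OC(C)=O | intermediate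
20 | 2,2,2-trichloroethyl 6-[(8Z,10R)-10-acetoxypentadec-8-en-1-yl]-2,4-dihydroxybenzoate | CCCCC[C@H](/C=C\CCCCCCCc1cc(O)cc(O)c1C(=O)OCC(Cl)(Cl)Cl)OC(C)=O | intermediate
21 | 6-[(8Z,10R)-10-acetoxypentadec-8-en-1-yl]-2,4-dihydroxybenzoic acid | CCCCC[C@H](/C=C\CCCCCCCc1cc(O)cc(O)c1C(=O)O)OC(C)=O | target

**Step count**

Total: 11 steps. Longest linear sequence: 9 steps (steps 1–7, 10, 11, from (R)-oct-1-yn-3-ol). The diene branch is 2 steps (8, 9).

**Steps most likely to fail, with fallbacks**

Step 10. The acyclic diene may decompose thermally or hydrolyse faster than it adds to the only moderately activated, β-alkylated ynoate. Aromatisation may also go partly by loss of the silyloxy group rather than the methoxy group from the ketal carbon, leaving an O-methyl ether at C2. The fallback replaces elimination-driven aromatisation by an Alder–Rickert sequence with a cyclic, s-cis-locked diene that has no methoxy group. It sets out from 13 and returns at 20. Commercial 5,5-dimethylcyclohexane-1,3-dione is silylated (Me3SiCl, Et3N) to 5,5-dimethyl-3-(trimethylsilyloxy)cyclohex-2-en-1-one F1. Kinetic deprotonation with LiN(iPr)2 and Me3SiCl trapping then gives 5,5-dimethyl-1,3-bis(trimethylsilyloxy)cyclohexa-1,3-diene F2. Heating 13 with F2 (neat or in toluene, 140–160 °C, sealed tube) should give the bicyclic adduct 2,2,2-trichloroethyl 3-[(8Z,10R)-10-acetoxypentadec-8-en-1-yl]-8,8-dimethyl-1,5-bis(trimethylsilyloxy)bicyclo[2.2.2]octa-2,5-diene-2-carboxylate F3. F3 should lose 2-methylpropene by retro-Diels–Alder reaction under the same conditions to give 2,2,2-trichloroethyl 6-[(8Z,10R)-10-acetoxypentadec-8-en-1-yl]-2,4-bis(trimethylsilyloxy)benzoate F4. Brief treatment of F4 with dilute HCl in THF gives 20. The regiochemistry follows the same polarity argument.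

Step 4. Substitution at the primary chloride may be slow, so that elimination or base-induced prototropic isomerisation of the Z-allylic silyl ether in the strongly basic DMSO medium competes. The fallback uses a better leaving group and a less basic, non-DMSO alkynylation. It sets out from 6 and returns at 8. Finkelstein exchange (NaI, acetone, reflux) gives (8Z,10R)-10-(tert-butyldimethylsilyloxy)-1-iodopentadec-8-ene F5. Alkylation of LiC≡CSiMe3 (from ethynyltrimethylsilane and n-BuLi) with F5 in THF/DMPU, −78 °C → rt, gives (10Z,12R)-12-(tert-butyldimethylsilyloxy)-1-(trimethylsilyl)heptadec-10-en-1-yne F6. C-desilylation of F6 with K2CO3 in MeOH gives 8.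

Step 5. The lithium acetylide may add a second time to the newly formed, activated ynoate, or may attack the trichloromethyl group by halogen–metal exchange, eroding conversion. The fallback separates C–C bond formation from ester formation. It sets out from 8 and returns at 11. Deprotonation with n-BuLi and carboxylation with CO2 (THF, −78 °C → rt, acidic work-up) gives (11Z,13R)-13-(tert-butyldimethylsilyloxy)octadec-11-en-2-ynoic acid F7. Steglich esterification of F7 with 2,2,2-trichloroethanol (DCC, DMAP (cat.), CH2Cl2, 0 °C) gives 11.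

**Further compounds**

F1 | step 10 | 5,5-dimethyl-3-(trimethylsilyloxy)cyclohex-2-en-1-one | CC1(C)CC(=O)C=C(O[Si](C)(C)C)C1
F2 | step 10 | 5,5-dimethyl-1,3-bis(trimethylsilyloxy)cyclohexa-1,3-diene | C[Si](C)(C)OC1=CC(O[Si](C)(C)C)=CC(C)(C)C1
F3 | step 10 | 2,2,2-trichloroethyl 3-[(8Z,10R)-10-acetoxypentadec-8-en-1-yl]-8,8-dimethyl-1,5-bis(trimethylsilyloxy)bicyclo[2.2.2]octa-2,5-diene-2-carboxylate | CCCCC[C@H](/C=C\CCCCCCCC1=C(C(=O)OCC(Cl)(Cl)Cl)C2(O[Si](C)(C)C)CC(C)(C)C1C(O[Si](C)(C)C)=C2)OC(C)=O
F4 | step 10 | 2,2,2-trichloroethyl 6-[(8Z,10R)-10-acetoxypentadec-8-en-1-yl]-2,4-bis(trimethylsilyloxy)benzoate | CCCCC[C@H](/C=C\CCCCCCCc1cc(O[Si](C)(C)C)cc(O[Si](C)(C)C)c1C(=O)OCC(Cl)(Cl)Cl)OC(C)=O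
F5 | step 4 | (8Z,10R)-10-(tert-butyldimethylsilyloxy)-1-iodopentadec-8-ene | CCCCC[C@H](/C=C\CCCCCCCI)O[Si](C)(C)C(C)(C)C
F6 | step 4 | (10Z,12R)-12-(tert-butyldimethylsilyloxy)-1-(trimethylsilyl)heptadec-10-en-1-yne | CCCCC[C@H](/C=C\CCCCCCCC#C[Si](C)(C)C)O[Si](C)(C)C(C)(C)C
F7 | step 5 | (11Z,13R)-13-(tert-butyldimethylsilyloxy)octadec-11-en-2-ynoic acid | CCCCC[C@H](/C=C\CCCCCCCC#CC(=O)O)O[Si](C)(C)C(C)(C)C
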